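The benzene ring (C1 CH3, C2 Br, C3 OH, C4 OH, C5 Br, C6 Br) is cut at C2–C3 and C5–C6. The feature exploited is that C6–C1(CH3)–C2 is a three-carbon 1,3-dielectrophile with interchangeable ends (masked 2-methylmalonaldehyde). C3(O), C4(O) and C5 map onto the γ-, keto and α-carbons of 4-methoxyacetoacetate. One TiCl4-mediated [3+3] cyclocondensation joins the open-chain diene MeO(Me3SiO)C=CH–C(OSiMe3)=CH–OMe with 3-ethoxy-2-methylacrolein. It forms both bonds, closes and aromatises the ring, and leaves an ester on C5 as a placeholder for bromine. Global demethylation and a triple bromination, one event decarboxylative, complete the route.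

Key step: step 3

Assumption: the C=C geometries drawn for the silyl enol ethers and the open-chain intermediate are the expected or reactive ones. Isomer mixtures serve equally, because no such geometry and no transient stereocentre survives aromatisation. The target has no stereocentre.

Step 1
Reactants: 1 methyl 4-methoxy-3-oxobutanoate (methyl 4-methoxyacetoacetate); 2 chlorotrimethylsilane
Product: 3 methyl (Z)-4-methoxy-3-(trimethylsilyloxy)but-2-enoate
Conditions: Me3SiCl (1.5 equiv), Et3N (1.6 equiv), toluene, 20 °C, 2–3 d; filter under Ar, concentrate
Reagents that add atoms: chlorotrimethylsilane, C[Si](C)(C)Cl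
Why: Amine-mediated O-silylation of the strongly enolised β-keto ester gives the conjugated silyl enol ether, the standard first stage in making 1,3-bis(silyloxy)dienes, and the ester and ether groups are inert to these conditions.

Step 2
Reactants: 3 methyl (Z)-4-methoxy-3-(trimethylsilyloxy)but-2-enoate; 2 chlorotrimethylsilane
Product: 4 (1Z,3Z)-1,4-dimethoxy-1,3-bis(trimethylsilyloxy)buta-1,3-diene
Conditions: LiN(i-Pr)2 (commercial solution, 1.3 equiv), THF, −78 °C, 1 h; Me3SiCl (1.5 equiv), −78 → 20 °C; hexane, filter under Ar, used crude
Reagents that add atoms: chlorotrimethylsilane, C[Si](C)(C)Cl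
Why: Kinetic γ-deprotonation of the β-silyloxy enoate at the CH2OMe carbon gives the extended lithium dienolate, which Me3SiCl traps on the ester oxygen (O-silylation to a silyl ketene acetal), the established access to 4-alkoxy-substituted 1,3-bis(silyloxy)dienes.

Step 3
Reactants: 4 (1Z,3Z)-1,4-dimethoxy-1,3-bis(trimethylsilyloxy)buta-1,3-diene; 5 (E)-3-ethoxy-2-methylacrolein
Product: 7 methyl 2-hydroxy-3-methoxy-5-methylbenzoate, via open-chain keto-enal 6 (not isolated)
Conditions: 4 (1.2 equiv), 5 (1.0 equiv), TiCl4 (1.1 equiv), CH2Cl2 (concentrated), −78 → 20 °C, 16 h; then 10% aq. HCl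
Reagents that add atoms: none
Why: TiCl4 activates the vinylogous formate 5, and the methoxy-bearing terminus of 4, the most nucleophilic site of a 1,3-bis(silyloxy)diene, attacks it in a vinylogous Mukaiyama aldol/addition–elimination event that makes C2–C3 and, after loss of the ethoxy group, gives the titanium-bound keto-enal 6. The remaining β-keto ester enolate carbon (future C5) then adds to the aldehyde carbon (future C6) in a 6-exo-trig intramolecular aldol (Knoevenagel-type) closure of the only ring, the Lewis acid letting the C=C of 6 reach the cis geometry that closure requires. Elimination of the titanium-bound oxygen and enolisation of the former ketone (C4) are driven by aromatisation, so the sequence ends at the hydrogen-bonded salicylate 7. The closest known reaction type is the TiCl4-mediated formal [3+3] cyclocondensation of 1,3-bis(silyloxy)-1,3-dienes, 4-alkoxy-substituted ones included, with 3-alkoxy- or 3-silyloxy-enones and malonaldehyde acetals to give salicylates. No stereocentre survives, and orientation is immaterial because both electrophilic carbons of 5 flank the same C(CH3), so either mode of docking gives 7. The only selectivity needed is ring closure over oligomerisation or premature desilylation, secured by adding TiCl4 at −78 °C to a concentrated mixture of the partners and warming slowly.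

Step 4
Reactants: 7 methyl 2-hydroxy-3-methoxy-5-methylbenzoate
Product: 8 2,3-dihydroxy-5-methylbenzoic acid
Conditions: 48% aq. HBr, AcOH, reflux, Ar
Reagents that add atoms: water, O
Why: Hot aqueous HBr in acetic acid hydrolyses the methyl ester (acid-catalysed acyl–oxygen hydrolysis) and cleaves the protonated aryl methyl ether by SN2 attack of bromide on its methyl group, a classical global demethylation that the ring methyl, phenol and singly ortho-hydroxy-activated carboxyl group tolerate.

Step 5
Reactants: 8 2,3-dihydroxy-5-methylbenzoic acid
Product: 10 3,4,6-tribromo-5-methylbenzene-1,2-diol, via 4,6-dibromo-2,3-dihydroxy-5-methylbenzoic acid 9 (not isolated)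
Conditions: Br2 (3.05 equiv), aq. AcOH, 0 → 40 °C, dark; aq. NaHSO3 wash
Reagents that add atoms: bromine, BrBr
Why: Electrophilic aromatic bromination at C2–H and C6–H (target numbering, ortho and para to the C3 hydroxyl) is followed by ipso attack at C5 (ortho to the C4 hydroxyl) with loss of CO2, the classical bromodecarboxylation of salicylic acids, while near-exact stoichiometry, darkness and the reductive wash hold back catechol oxidation and attack at the methyl group.

Compound list
1 | methyl 4-methoxy-3-oxobutanoate (methyl 4-methoxyacetoacetate) | COCC(=O)CC(=O)OC | starting material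
2 | chlorotrimethylsilane | C[Si](C)(C)Cl | starting material
3 | methyl (Z)-4-methoxy-3-(trimethylsilyloxy)but-2-enoate | COC/C(O[Si](C)(C)C)=C/C(=O)OC | intermediate
4 | (1Z,3Z)-1,4-dimethoxy-1,3-bis(trimethylsilyloxy)buta-1,3-diene | CO/C(O[Si](C)(C)C)=C/C(O[Si](C)(C)C)=C/OC | intermediate
5 | (E)-3-ethoxy-2-methylacrolein | CCO/C=C(\C)C=O | starting material
6 | methyl (Z)-4-methoxy-6-methyl-3,7-dioxohept-5-enoate (racemic, written in neutral form, not isolated) | COC(=O)CC(=O)C(OC)/C=C(/C)C=O | intermediate
7 | methyl 2-hydroxy-3-methoxy-5-methylbenzoate | COC(=O)c1cc(C)cc(OC)c1O | intermediate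
8 | 2,3-dihydroxy-5-methylbenzoic acid | Cc1cc(O)c(O)c(C(=O)O)c1 | intermediate
9 | 4,6-dibromo-2,3-dihydroxy-5-methylbenzoic acid (not isolated) | Cc1c(Br)c(O)c(O)c(C(=O)O)c1Br | intermediate
10 | 3,4,6-tribromo-5-methylbenzene-1,2-diol | Cc1c(Br)c(O)c(O)c(Br)c1Br | target

Total step count: 5. Longest linear sequence: 5 steps (1 → 3 → 4 → 7 → 8 → 10).

Steps most likely to fail

1. Step 3. The coupling may halt after the first C–C bond. Stoichiometric TiCl4 may also desilylate the diene and oligomerise the electron-rich enal faster than the two partners combine. The fallback sets out from 4 and 5 and comes back at 7. The enal is taken out of play by converting 5 with HC(OEt)3 and EtOH under catalytic TsOH into the saturated bis-acetal 1,1,3,3-tetraethoxy-2-methylpropane F1. F1 and 4 are then combined under catalytic Me3SiOTf in CH2Cl2 from −78 °C to room temperature. Both ring bonds then arise by Mukaiyama-type substitution of acetal-derived oxocarbenium ions, without a stoichiometric metal halide. The acidic aqueous work-up expels the remaining ethanol and aromatises to 7.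

2. Step 5. Bromine may oxidise the catechol to the ortho-quinone level, or attack the methyl-bearing carbon or the side chain. The ipso substitution may also lag, so that the carboxyl group is retained. The fallback sets out from 8 and comes back at 10, and it separates loss of CO2 from halogenation. Compound 8 is heated in quinoline at about 200 °C under argon (thermal protodecarboxylation of a salicylic acid) to give 4-methylbenzene-1,2-diol F2. This needs only three ordinary C–H brominations, run with Br2 (3 equiv) in anhydrous CHCl3–AcOH at 0 °C with a NaHSO3 wash, to reach 10.

3. Step 2. Deprotonation may be incomplete or accompanied by C-silylation, and the ketene-acetal silyl group may be lost by adventitious hydrolysis during isolation. The fallback sets out from 1 and 5 and comes back at 7, and it dispenses with silicon. Compound 1 is converted into its dianion (NaH, then n-BuLi, THF, 0 → −78 °C). The γ-carbon of the dianion adds to the aldehyde of 5 to give methyl (E)-7-ethoxy-5-hydroxy-4-methoxy-6-methyl-3-oxohept-6-enoate F3 as a diastereomer mixture. TsOH in warm toluene then ionises the allylic alcohol with loss of ethanol to the transposed enal 6. Intramolecular Knoevenagel condensation with dehydration gives 7.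

Further compounds
F1 | step 3 | 1,1,3,3-tetraethoxy-2-methylpropane | CCOC(OCC)C(C)C(OCC)OCC
F2 | step 5 | 4-methylbenzene-1,2-diol | Cc1ccc(O)c(O)c1
F3 | step 2 | methyl (E)-7-ethoxy-5-hydroxy-4-methoxy-6-methyl-3-oxohept-6-enoate (diastereomer mixture) | COC(=O)CC(=O)C(OC)C(O)/C(C)=C/OCC
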